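## Retrosynthetic overview

1. Last C–C bond: Stille coupling of a core (E)-vinylstannane with the (2E,4E)-5-bromodienamide of 2-amino-3-hydroxycyclopent-2-enone. Ring C is bought as cyclopentane-1,3-dione and joined last.
2. Tertiary carbinol: 1,2-addition of (E)-2-(tributylstannyl)vinyllithium to an epoxy quinone monoketal, anti to the oxirane; the ketal is unmasked afterwards.
3. Ring order: six-membered ring A comes from 2,5-dimethoxyaniline by oxidative dearomatisation to the quinone monoketal; oxirane ring B is then closed on it by chiral phase-transfer nucleophilic epoxidation.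
4. Upper amide: the aniline is acylated at the outset with (2E,4R)-2,4-dimethyloct-2-enoyl chloride, made by Wittig olefination of (R)-2-methylhexanal.
5. Side-chain stereocentre: lipase desymmetrisation of 2-methylpropane-1,3-diol, then copper-catalysed propyl coupling on the acetate-bearing arm.

Assumption: the cinchonine-derived salt N-benzylcinchoninium chloride is taken to give the (1S,6R)-epoxide needed here, its cinchonidine-derived pseudoenantiomer giving the antipodal epoxide.

## Route

Step 1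
Reactants: 1 2-methylpropane-1,3-diol
Product: 2 (S)-3-hydroxy-2-methylpropyl acetate
Conditions: lipase from Pseudomonas fluorescens (immobilised), vinyl acetate (3 equiv), CHCl3, 25 °C; stopped at ca. 35% diacetate
Reagents that add atoms: vinyl acetate, CC(=O)OC=C
Why: Lipase-catalysed irreversible transesterification desymmetrises the prochiral diol by acylating the pro-S hydroxymethyl group, and the slower second acylation consumes mainly the minor (R)-monoacetate, so the stereocentre is set as S in ≥98% ee.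

Step 2
Reactants: 2 (S)-3-hydroxy-2-methylpropyl acetate
Product: 3 (R)-3-[(tert-butyldiphenylsilyl)oxy]-2-methylpropyl acetate
Conditions: TBDPSCl (1.1 equiv), imidazole (2.2 equiv), CH2Cl2, 0 °C → rt
Reagents that add atoms: tert-butyl(chloro)diphenylsilane, CC(C)(C)[Si](Cl)(c1ccccc1)c1ccccc1
Why: Imidazole-mediated silylation of the primary alcohol is done at once so that 1,3-acyl migration cannot erode the ee; the stereocentre is untouched and its descriptor changes to R only through CIP priorities.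

Step 3
Reactants: 3 (R)-3-[(tert-butyldiphenylsilyl)oxy]-2-methylpropyl acetate
Product: 4 (R)-3-[(tert-butyldiphenylsilyl)oxy]-2-methylpropan-1-ol
Conditions: K2CO3 (0.2 equiv), MeOH, rt
Reagents that add atoms: none
Why: Base-catalysed transesterification (methanolysis) removes the acetate while the hindered silyl ether is stable, and no bond to the stereocentre is broken.

Step 4
Reactants: 4 (R)-3-[(tert-butyldiphenylsilyl)oxy]-2-methylpropan-1-ol
Product: 5 (S)-3-[(tert-butyldiphenylsilyl)oxy]-2-methylpropyl 4-methylbenzenesulfonate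
Conditions: TsCl (1.3 equiv), Et3N (2 equiv), DMAP (cat.), CH2Cl2, 0 °C → rt
Reagents that add atoms: 4-methylbenzenesulfonyl chloride, Cc1ccc(cc1)S(Cl)(=O)=O
Why: Sulfonylation of the primary alcohol installs the leaving group for the sp3–sp3 coupling without touching the stereocentre (descriptor S by priority change only).

Step 5
Reactants: 5 (S)-3-[(tert-butyldiphenylsilyl)oxy]-2-methylpropyl 4-methylbenzenesulfonate; 6 n-propylmagnesium bromide
Product: 7 (R)-tert-butyl[(2-methylhexyl)oxy]diphenylsilane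
Conditions: 6 (3 equiv), Li2CuCl4 (5 mol%), THF, −78 °C → rt
Reagents that add atoms: none
Why: Copper-catalysed Grignard cross-coupling with a primary tosylate (Kochi–Schlosser type) forms the C–C bond at the CH2 next to the stereocentre, which takes no part and stays intact.

Step 6
Reactants: 7 (R)-tert-butyl[(2-methylhexyl)oxy]diphenylsilane
Product: 8 (R)-2-methylhexan-1-ol
Conditions: Bu4NF (1.2 equiv), THF, rt; careful concentration (volatile)
Reagents that add atoms: none
Why: Fluoride-mediated desilylation is driven by the strong Si–F bond and leaves the stereocentre alone.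

Step 7
Reactants: 8 (R)-2-methylhexan-1-ol; 9 ethyl 2-(triphenyl-λ5-phosphanylidene)propanoate
Product: 11 ethyl (2E,4R)-2,4-dimethyloct-2-enoate, via (R)-2-methylhexanal 10 (not isolated)
Conditions: TEMPO (10 mol%), PhI(OAc)2 (1.1 equiv), CH2Cl2, rt; then 9 (1.3 equiv), rt → 40 °C
Reagents that add atoms: none
Why: TEMPO/PhI(OAc)2 oxidation stops at the aldehyde without epimerising the α-centre, and in-situ Wittig olefination with the stabilised α-methyl ylide gives the trisubstituted (E)-enoate (E:Z ≥ 95:5) before the volatile aldehyde can racemise.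

Step 8
Reactants: 11 ethyl (2E,4R)-2,4-dimethyloct-2-enoate
Product: 12 (2E,4R)-2,4-dimethyloct-2-enoic acid
Conditions: LiOH·H2O (3 equiv), THF/MeOH/H2O, 40 °C; then 1 M HCl
Reagents that add atoms: lithium hydroxide, [Li+].[OH-]
Why: Saponification by acyl–oxygen cleavage; the γ-stereocentre is not acidic enough to epimerise under hydroxide.

Step 9
Reactants: 12 (2E,4R)-2,4-dimethyloct-2-enoic acid
Product: 13 (2E,4R)-2,4-dimethyloct-2-enoyl chloride
Conditions: (COCl)2 (1.5 equiv), DMF (cat.), CH2Cl2, 0 °C → rt; concentrated and used crude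
Reagents that add atoms: oxalyl chloride, ClC(=O)C(Cl)=O
Why: Acid chloride formation through the catalytic chloroiminium (Vilsmeier-type) species is neutral and does not isomerise the trisubstituted alkene.

Step 10
Reactants: 13 (2E,4R)-2,4-dimethyloct-2-enoyl chloride; 14 2,5-dimethoxyaniline
Product: 15 (2E,4R)-N-(2,5-dimethoxyphenyl)-2,4-dimethyloct-2-enamide
Conditions: pyridine (2 equiv), CH2Cl2, 0 °C → rt
Reagents that add atoms: none
Why: N-acylation of the electron-rich aniline by the acid chloride (amide formation) is fast and clean.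

Step 11
Reactants: 15 (2E,4R)-N-(2,5-dimethoxyphenyl)-2,4-dimethyloct-2-enamide
Product: 16 (2E,4R)-N-(6,6-dimethoxy-3-oxocyclohexa-1,4-dien-1-yl)-2,4-dimethyloct-2-enamide
Conditions: PhI(OAc)2 (1.2 equiv), MeOH, 0 °C → rt; aq. NaHCO3 work-up
Reagents that add atoms: methanol, CO; water, O
Why: Oxidative dearomatisation with PhI(OAc)2 delivers methanol to the methoxy-bearing carbon ortho to nitrogen, and hydrolysis of the resulting vinylogous imidate gives the p-quinone monoketal whose free carbonyl is the vinylogous amide.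

Step 12
Reactants: 16 (2E,4R)-N-(6,6-dimethoxy-3-oxocyclohexa-1,4-dien-1-yl)-2,4-dimethyloct-2-enamide
Product: 17 (2E,4R)-N-[(1S,6R)-2,2-dimethoxy-5-oxo-7-oxabicyclo[4.1.0]hept-3-en-3-yl]-2,4-dimethyloct-2-enamide
Conditions: t-BuOOH (70% aq., 3 equiv), NaOH (1 M aq.), N-benzylcinchoninium chloride (10 mol%), toluene, 0 °C → rt; recrystallisation
Reagents that add atoms: tert-butyl hydroperoxide, CC(C)(C)OO
Why: Weitz–Scheffer nucleophilic epoxidation under chiral phase-transfer catalysis: the peroxide anion paired with the cinchoninium cation attacks one face of the only enone alkene not deactivated by nitrogen, setting both cis oxirane centres under catalyst control (the remote side-chain centre has no influence), and the minor diastereomer is removed by recrystallisation.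

Step 13
Reactants: 17 (2E,4R)-N-[(1S,6R)-2,2-dimethoxy-5-oxo-7-oxabicyclo[4.1.0]hept-3-en-3-yl]-2,4-dimethyloct-2-enamide; 18 (E)-1,2-bis(tributylstannyl)ethene
Product: 20 (2E,4R)-N-[(1S,5R,6R)-5-hydroxy-2,2-dimethoxy-5-[(E)-2-(tributylstannyl)ethenyl]-7-oxabicyclo[4.1.0]hept-3-en-3-yl]-2,4-dimethyloct-2-enamide, via (E)-2-(tributylstannyl)vinyllithium 19 (not isolated)
Conditions: 18 (3.2 equiv), n-BuLi (3.0 equiv), THF, −78 °C, 1 h; then 17, −78 °C; aq. NH4Cl
Reagents that add atoms: none
Why: Tin–lithium exchange gives the (E)-vinyllithium, which (after one equivalent removes the N–H) adds 1,2 to the only free ketone from the face opposite the adjacent oxirane oxygen, setting the tertiary carbinol with OH cis to the epoxide (descriptor R here only because tin raises the vinyl priority) and keeping the E-alkene.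

Step 14
Reactants: 20 (2E,4R)-N-[(1S,5R,6R)-5-hydroxy-2,2-dimethoxy-5-[(E)-2-(tributylstannyl)ethenyl]-7-oxabicyclo[4.1.0]hept-3-en-3-yl]-2,4-dimethyloct-2-enamide
Product: 21 (2E,4R)-N-[(1S,5R,6R)-5-hydroxy-2-oxo-5-[(E)-2-(tributylstannyl)ethenyl]-7-oxabicyclo[4.1.0]hept-3-en-3-yl]-2,4-dimethyloct-2-enamide
Conditions: montmorillonite K10 clay (acid-treated aluminosilicate, idealised Al2Si4O10(OH)2·nH2O), CH2Cl2, rt
Reagents that add atoms: water, O
Why: Mild heterogeneous acid-catalysed ketal hydrolysis unmasks the enone ketone while the epoxide, tertiary alcohol and C–Sn bond survive the non-nucleophilic, weakly acidic surface.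

Step 15
Reactants: 22 potassium (1E,3E)-5-oxopenta-1,3-dien-1-olate (glutaconaldehyde potassium salt)
Product: 23 (2E,4E)-5-bromopenta-2,4-dienal
Conditions: Ph3PBr2 (1.1 equiv), CH2Cl2, 0 °C → rt
Reagents that add atoms: dibromotriphenylphosphorane, BrP(Br)(c1ccccc1)(c1ccccc1)c1ccccc1
Why: Appel-type deoxybromination of a vinylogous carboxylate: O-phosphonium activation then addition–elimination by bromide gives the thermodynamic E,E bromodienal.

Step 16
Reactants: 23 (2E,4E)-5-bromopenta-2,4-dienal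
Product: 24 (2E,4E)-5-bromopenta-2,4-dienoic acid
Conditions: NaClO2, NaH2PO4, 2-methylbut-2-ene, t-BuOH/H2O, rt
Reagents that add atoms: sodium chlorite, [Na+].[O-]Cl=O
Why: Pinnick oxidation is chemoselective for the aldehyde and leaves the diene and vinyl bromide geometry intact.

Step 17
Reactants: 25 cyclopentane-1,3-dione
Product: 26 2-nitrocyclopentane-1,3-dione
Conditions: fuming HNO3 (1.1 equiv), AcOH, 10 °C
Reagents that add atoms: nitric acid, O[N+](=O)[O-]
Why: Electrophilic nitration of the enol of the 1,3-dione occurs at the doubly activated C2.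

Step 18
Reactants: 26 2-nitrocyclopentane-1,3-dione
Product: 27 2-amino-3-hydroxycyclopent-2-en-1-one hydrochloride
Conditions: H2 (1 atm), 10% Pd/C, HCl (1.1 equiv), EtOH, rt
Reagents that add atoms: hydrogen chloride, Cl
Why: Catalytic hydrogenation reduces the nitro group to the amine, which is trapped as its hydrochloride to prevent self-condensation.

Step 19
Reactants: 24 (2E,4E)-5-bromopenta-2,4-dienoic acid
Product: 28 (2E,4E)-5-bromopenta-2,4-dienoyl chloride
Conditions: (COCl)2 (1.3 equiv), DMF (cat.), CH2Cl2, 0 °C → rt; concentrated and used crude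
Reagents that add atoms: oxalyl chloride, ClC(=O)C(Cl)=O
Why: Acid chloride formation via the catalytic chloroiminium species proceeds without E/Z isomerisation of the diene.

Step 20
Reactants: 28 (2E,4E)-5-bromopenta-2,4-dienoyl chloride; 27 2-amino-3-hydroxycyclopent-2-en-1-one hydrochloride
Product: 29 (2E,4E)-5-bromo-N-(2-hydroxy-5-oxocyclopent-1-en-1-yl)penta-2,4-dienamide
Conditions: 27 (1.1 equiv), Et3N (2.5 equiv), DMF/CH2Cl2, 0 °C → rt; dilute HCl wash
Reagents that add atoms: none
Why: N-acylation of the liberated amine gives the amide, any enol ester formed first transferring its acyl group to nitrogen (O→N acyl shift) to reach the thermodynamically preferred product.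

Step 21
Reactants: 21 (2E,4R)-N-[(1S,5R,6R)-5-hydroxy-2-oxo-5-[(E)-2-(tributylstannyl)ethenyl]-7-oxabicyclo[4.1.0]hept-3-en-3-yl]-2,4-dimethyloct-2-enamide; 29 (2E,4E)-5-bromo-N-(2-hydroxy-5-oxocyclopent-1-en-1-yl)penta-2,4-dienamide
Product: 30 (2E,4R)-N-[(1S,5S,6R)-5-hydroxy-5-[(1E,3E,5E)-7-[(2-hydroxy-5-oxocyclopent-1-en-1-yl)amino]-7-oxohepta-1,3,5-trien-1-yl]-2-oxo-7-oxabicyclo[4.1.0]hept-3-en-3-yl]-2,4-dimethyloct-2-enamide (CNP0259711.1)
Conditions: PdCl2(MeCN)2 (10 mol%), DMF, rt, dark
Reagents that add atoms: none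
Why: Ligand-free Stille cross-coupling (zerovalent palladium formed in situ) joins the two sp2 carbons with retention of both alkene geometries to give the all-E triene under neutral conditions that spare the free OH, enol, epoxide and enone.

## Compound list

1 | 2-methylpropane-1,3-diol | CC(CO)CO | starting material
2 | (S)-3-hydroxy-2-methylpropyl acetate | CC(=O)OC[C@@H](C)CO | intermediate
3 | (R)-3-[(tert-butyldiphenylsilyl)oxy]-2-methylpropyl acetate | CC(=O)OC[C@@H](C)CO[Si](c1ccccc1)(c1ccccc1)C(C)(C)C | intermediate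
4 | (R)-3-[(tert-butyldiphenylsilyl)oxy]-2-methylpropan-1-ol | OC[C@@H](C)CO[Si](c1ccccc1)(c1ccccc1)C(C)(C)C | intermediate
5 | (S)-3-[(tert-butyldiphenylsilyl)oxy]-2-methylpropyl 4-methylbenzenesulfonate | Cc1ccc(cc1)S(=O)(=O)OC[C@@H](C)CO[Si](c1ccccc1)(c1ccccc1)C(C)(C)C | intermediate
6 | n-propylmagnesium bromide | CCC[Mg]Br | starting material
7 | (R)-tert-butyl[(2-methylhexyl)oxy]diphenylsilane | CCCC[C@@H](C)CO[Si](c1ccccc1)(c1ccccc1)C(C)(C)C | intermediate
8 | (R)-2-methylhexan-1-ol | CCCC[C@@H](C)CO | intermediate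
9 | ethyl 2-(triphenyl-λ5-phosphanylidene)propanoate | CCOC(=O)C(C)=P(c1ccccc1)(c1ccccc1)c1ccccc1 | starting material
10 | (R)-2-methylhexanal (not isolated) | CCCC[C@@H](C)C=O | intermediate
11 | ethyl (2E,4R)-2,4-dimethyloct-2-enoate | CCCC[C@@H](C)/C=C(\C)C(=O)OCC | intermediate
12 | (2E,4R)-2,4-dimethyloct-2-enoic acid | CCCC[C@@H](C)/C=C(\C)C(=O)O | intermediate
13 | (2E,4R)-2,4-dimethyloct-2-enoyl chloride | CCCC[C@@H](C)/C=C(\C)C(=O)Cl | intermediate
14 | 2,5-dimethoxyaniline | COc1ccc(OC)c(N)c1 | starting material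
15 | (2E,4R)-N-(2,5-dimethoxyphenyl)-2,4-dimethyloct-2-enamide | CCCC[C@@H](C)/C=C(\C)C(=O)Nc1cc(OC)ccc1OC | intermediate
16 | (2E,4R)-N-(6,6-dimethoxy-3-oxocyclohexa-1,4-dien-1-yl)-2,4-dimethyloct-2-enamide | CCCC[C@@H](C)/C=C(\C)C(=O)NC1=CC(=O)C=CC1(OC)OC | intermediate
17 | (2E,4R)-N-[(1S,6R)-2,2-dimethoxy-5-oxo-7-oxabicyclo[4.1.0]hept-3-en-3-yl]-2,4-dimethyloct-2-enamide | CCCC[C@@H](C)/C=C(\C)C(=O)NC1=CC(=O)[C@@H]2O[C@@H]2C1(OC)OC | intermediate
18 | (E)-1,2-bis(tributylstannyl)ethene | CCCC[Sn](CCCC)(CCCC)/C=C/[Sn](CCCC)(CCCC)CCCC | starting material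
19 | (E)-2-(tributylstannyl)vinyllithium (not isolated) | [Li]/C=C/[Sn](CCCC)(CCCC)CCCC | intermediate
20 | (2E,4R)-N-[(1S,5R,6R)-5-hydroxy-2,2-dimethoxy-5-[(E)-2-(tributylstannyl)ethenyl]-7-oxabicyclo[4.1.0]hept-3-en-3-yl]-2,4-dimethyloct-2-enamide (OH cis to oxirane O) | CCCC[C@@H](C)/C=C(\C)C(=O)NC1=C[C@@](O)(/C=C/[Sn](CCCC)(CCCC)CCCC)[C@@H]2O[C@@H]2C1(OC)OC | intermediate
21 | (2E,4R)-N-[(1S,5R,6R)-5-hydroxy-2-oxo-5-[(E)-2-(tributylstannyl)ethenyl]-7-oxabicyclo[4.1.0]hept-3-en-3-yl]-2,4-dimethyloct-2-enamide | CCCC[C@@H](C)/C=C(\C)C(=O)NC1=C[C@@](O)(/C=C/[Sn](CCCC)(CCCC)CCCC)[C@@H]2O[C@@H]2C1=O | intermediate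
22 | potassium (1E,3E)-5-oxopenta-1,3-dien-1-olate (glutaconaldehyde potassium salt) | [K+].[O-]/C=C/C=C/C=O | starting material
23 | (2E,4E)-5-bromopenta-2,4-dienal | Br/C=C/C=C/C=O | intermediate
24 | (2E,4E)-5-bromopenta-2,4-dienoic acid | Br/C=C/C=C/C(=O)O | intermediate
25 | cyclopentane-1,3-dione | O=C1CCC(=O)C1 | starting material
26 | 2-nitrocyclopentane-1,3-dione | O=C1CCC(=O)C1[N+](=O)[O-] | intermediate
27 | 2-amino-3-hydroxycyclopent-2-en-1-one hydrochloride | NC1=C(O)CCC1=O.Cl | intermediate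
28 | (2E,4E)-5-bromopenta-2,4-dienoyl chloride | Br/C=C/C=C/C(=O)Cl | intermediate
29 | (2E,4E)-5-bromo-N-(2-hydroxy-5-oxocyclopent-1-en-1-yl)penta-2,4-dienamide | Br/C=C/C=C/C(=O)NC1=C(O)CCC1=O | intermediate
30 | (2E,4R)-N-[(1S,5S,6R)-5-hydroxy-5-[(1E,3E,5E)-7-[(2-hydroxy-5-oxocyclopent-1-en-1-yl)amino]-7-oxohepta-1,3,5-trien-1-yl]-2-oxo-7-oxabicyclo[4.1.0]hept-3-en-3-yl]-2,4-dimethyloct-2-enamide (CNP0259711.1) | CCCC[C@@H](C)/C=C(\C)C(=O)NC1=C[C@@](O)(/C=C/C=C/C=C/C(=O)NC2=C(O)CCC2=O)[C@@H]2O[C@@H]2C1=O | target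

## Step count and risks

Total step count: 21. Longest linear sequence: 15 steps (steps 1–14, then step 21).

Most likely to fail:

Step 12 (asymmetric epoxidation). The selectivity of the phase-transfer catalyst may be moderate, and because 16 already carries the side-chain centre the minor product is a remote diastereomer that can be hard to remove. The fallback sets the oxirane before the chiral acyl chain is attached. It sets out from 14: Boc2O in THF at reflux gives tert-butyl N-(2,5-dimethoxyphenyl)carbamate F1. PhI(OAc)2 in MeOH gives tert-butyl N-(6,6-dimethoxy-3-oxocyclohexa-1,4-dien-1-yl)carbamate F2. The same peroxide/cinchoninium epoxidation gives crystalline tert-butyl N-[(1S,6R)-2,2-dimethoxy-5-oxo-7-oxabicyclo[4.1.0]hept-3-en-3-yl]carbamate F3, now an enantiomer mixture that is brought to >99% ee by recrystallisation. LiN(SiMe3)2 in THF at −78 °C followed by 13 gives tert-butyl N-[(2E,4R)-2,4-dimethyloct-2-enoyl]-N-[(1S,6R)-2,2-dimethoxy-5-oxo-7-oxabicyclo[4.1.0]hept-3-en-3-yl]carbamate F4. Mg(ClO4)2 (cat.) in MeCN at 50 °C removes the Boc group selectively, and the route is rejoined at 17.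

Step 13 (vinyllithium addition). The acidic N–H, the deactivated vinylogous-amide ketone and the basic vinyllithium may give low conversion or epoxide damage. The fallback sets out from 17 and uses a smaller, less basic acetylide. Ethynylmagnesium bromide (4 equiv, THF, −78 → 0 °C) adds anti to the oxirane to give (2E,4R)-N-[(1S,5R,6R)-5-ethynyl-5-hydroxy-2,2-dimethoxy-7-oxabicyclo[4.1.0]hept-3-en-3-yl]-2,4-dimethyloct-2-enamide F5. Bu3SnH with PdCl2(PPh3)2 (2 mol%) in THF at 0 °C then effects syn, terminal-selective hydrostannylation of the hindered propargylic alcohol, and the route is rejoined at 20.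

Step 14 (ketal hydrolysis beside a vinylstannane). Acid may cause protodestannylation before the ketal is cleaved. The fallback reverses the endgame so that no C–Sn bond meets acid. It sets out from 20, which is coupled with 29 under the step 21 conditions (PdCl2(MeCN)2, DMF, rt) to give (2E,4R)-N-[(1S,5S,6R)-5-hydroxy-5-[(1E,3E,5E)-7-[(2-hydroxy-5-oxocyclopent-1-en-1-yl)amino]-7-oxohepta-1,3,5-trien-1-yl]-2,2-dimethoxy-7-oxabicyclo[4.1.0]hept-3-en-3-yl]-2,4-dimethyloct-2-enamide F6. Its ketal is then hydrolysed (the K10 clay of step 14 in CH2Cl2, or pyridinium p-toluenesulfonate in wet acetone), and the route is rejoined at 30.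

## Further compounds

F1 | step 12 | tert-butyl N-(2,5-dimethoxyphenyl)carbamate | COc1ccc(OC)c(NC(=O)OC(C)(C)C)c1
F2 | step 12 | tert-butyl N-(6,6-dimethoxy-3-oxocyclohexa-1,4-dien-1-yl)carbamate | CC(C)(C)OC(=O)NC1=CC(=O)C=CC1(OC)OC
F3 | step 12 | tert-butyl N-[(1S,6R)-2,2-dimethoxy-5-oxo-7-oxabicyclo[4.1.0]hept-3-en-3-yl]carbamate | CC(C)(C)OC(=O)NC1=CC(=O)[C@@H]2O[C@@H]2C1(OC)OC
F4 | step 12 | tert-butyl N-[(2E,4R)-2,4-dimethyloct-2-enoyl]-N-[(1S,6R)-2,2-dimethoxy-5-oxo-7-oxabicyclo[4.1.0]hept-3-en-3-yl]carbamate | CCCC[C@@H](C)/C=C(\C)C(=O)N(C(=O)OC(C)(C)C)C1=CC(=O)[C@@H]2O[C@@H]2C1(OC)OC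
F5 | step 13 | (2E,4R)-N-[(1S,5R,6R)-5-ethynyl-5-hydroxy-2,2-dimethoxy-7-oxabicyclo[4.1.0]hept-3-en-3-yl]-2,4-dimethyloct-2-enamide | CCCC[C@@H](C)/C=C(\C)C(=O)NC1=C[C@@](O)(C#C)[C@@H]2O[C@@H]2C1(OC)OC
F6 | step 14 | (2E,4R)-N-[(1S,5S,6R)-5-hydroxy-5-[(1E,3E,5E)-7-[(2-hydroxy-5-oxocyclopent-1-en-1-yl)amino]-7-oxohepta-1,3,5-trien-1-yl]-2,2-dimethoxy-7-oxabicyclo[4.1.0]hept-3-en-3-yl]-2,4-dimethyloct-2-enamide | CCCC[C@@H](C)/C=C(\C)C(=O)NC1=C[C@@](O)(/C=C/C=C/C=C/C(=O)NC2=C(O)CCC2=O)[C@@H]2O[C@@H]2C1(OC)OC
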